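## Analysis of the target

CNP0583011.0 is methyl 2-hydroxy-6-[2-(hydroxymethyl)-4,6-dimethoxyphenoxy]-4-methyl-3-(3-methylbut-2-en-1-yl)benzoate, a diaryl ether of two benzene rings. Ring A is a pentasubstituted benzoate (C1 CO2CH3, C2 aryloxy, C3 H, C4 CH3, C5 prenyl, C6 OH). Ring B is tetrasubstituted (C1' ether carbon, C2' CH2OH, C4' and C6' OCH3). The molecule has no stereocentre and the prenyl double bond has no geometric isomer, so the task is one of regiochemistry and functional-group tolerance. The sensitive groups are the prenyl alkene next to a free phenol (acid closes it to a 2,2-dimethylchroman), the benzylic alcohol on an electron-rich ring (it ionises easily), and the salicylate-type methyl ester. Two things make the synthesis hard. The ether oxygen lies between an ortho ester on ring A and two ortho substituents on ring B, and both rings are electron-rich, so nucleophilic aromatic substitution is excluded and copper-mediated couplings are slow. Ring A also carries five different groups in a fixed contiguous order that is awkward to reach by substitution of an arene. The strategy rests on one feature: C2 (aryloxy) and C3 (H) of ring A form a two-carbon unit with the pattern of an aryl ethynyl ether, while C1, C6, C5 and C4 with their ester, oxygen, prenyl and methyl groups map onto C3, C4, C5 and C6 of a 2-pyrone-3-carboxylate. Ring A can therefore be built by a [4+2] cycloaddition in which the ether oxygen arrives already bonded to the alkyne.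

## Retrosynthetic reasoning

**Protecting groups (24 from 23 from 22).** Target 24 is taken back to silyl ether 23 and then to acetate 22; no skeletal bond is cut. The benzylic hydroxyl of ring B has to be masked because a free alcohol would add to an ynol ether. The C6 oxygen of ring A has to be masked because, as a free acidic enol on the pyrone, it would protonate the ynol ether. A primary alkyl silyl ether and an aryl acetate are chosen because they are removed by fluoride and by base-mediated methanolysis, conditions under which the prenyl phenol, the benzylic alcohol and the methyl ester are safe. No acid is needed once ring A exists.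

**Key disconnection (22 to 8 and 20).** In 22 the C1–C2 and C3–C4 bonds of ring A are cut, which leads to acetoxypyrone 8 and aryl ethynyl ether 20, with bridged lactone 21 as the adduct that loses its lactone bridge. Cutting the aryl–oxygen bond on an intact arene would instead lead back to a coupling between a hindered phenol and a hindered, electron-rich aryl electrophile. The cut through ring A moves that C–O bond onto an alkyne carbon and turns four contiguous ring substituents into substituents of a pyrone made from acyclic carbonyl compounds. The forward reaction has to join the terminal CH of 20 to the methyl-bearing C6 of 8 and the aryloxy carbon to the ester-bearing C3; the polarisation of both partners points that way.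

**Ynol ether (20 from 17, 16, 15, then 12 and 13).** The triple bond of 20 is traced to the dichlorovinyl ether 17 by double dehalogenation with an organolithium base. The O–C(vinyl) bond of 15 is cut to phenol 12 and trichloroethylene 13. The forward reaction is addition of the phenoxide to dichloroacetylene 14 made in the flask, so the hindered C–O bond forms at a linear sp carbon. The vinylation is placed at the aldehyde stage (12 to 15) so that reduction to 16 and silylation to 17 never have to distinguish a phenol from a benzylic alcohol.

**Ring B phenol (12 from 11 from 9).** The formyl group of 12 is removed to give 2,4-dimethoxyphenol 11, which has only one free ortho position, so the formylation has no regiochemical choice. Phenol 11 is traced to the inexpensive aldehyde 9 by aryl migration to oxygen.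

**Pyrone (8 from 7 from 3 and 4).** Acetate 8 comes from hydroxypyrone 7. In 7 the C3–C4 and O1–C2 bonds are cut, giving β-keto ester 3 and malonyl half-ester chloride 4. This is preferred to acylating a methyl ketone at its internal α-carbon, which would depend on a regioselective enolisation. In 3 the prenyl-bearing carbon is fixed without ambiguity, and 4 brings the C3 ester with it. The forward reaction is O-acylation of the chelated enolate 5 to enol malonate 6, followed by Dieckmann closure onto the neighbouring methyl ester.

**β-Keto ester (3 from 1 and 2).** The C–C bond between the acetoacetate α-carbon and the allylic CH2 is cut, giving methyl acetoacetate 1 and prenyl bromide 2, a standard enolate alkylation.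

## Alternatives that were turned down

**Alternative 1:** Oxidative spirocyclisation of a benzophenone followed by retro-Claisen opening.
- Disconnection: the bond between the ring A C2 oxygen and ring B C1', with the ester carbon serving as a temporary ketone bridge between the rings.
- Forward key step: benzophenone A1, with a free C4' hydroxyl on ring B, is oxidised with PhI(OAc)2. The ring A hydroxyl attacks C1' of the oxidised ring and closes the five-membered furanone ring of racemic spiro grisadienone A2. Methoxide then cleaves the acyl–spiro carbon bond to give diaryl ether ester A3.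
- For: it follows the likely biogenesis; the hindered C–O bond forms intramolecularly in a five-membered ring; both rings start from ordinary arenes. On the C–O bond-forming event itself this plan is at least as strong as the chosen one.
- Against: the C4' oxygen must be free for the oxidation and methylated afterwards. The tetra-ortho-substituted benzophenone is itself a hindered target. The oxidant meets a prenyl alkene and two electron-rich rings. The retro-Claisen step competes with conjugate addition of methoxide to the dienone. The methoxymethyl ether must finally be removed with acid in the presence of the prenyl phenol and the benzylic alcohol. The substitution pattern of ring A still has to be set on an arene.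
- Comparison: the chosen strategy uses no oxidant and no acid, sets the ring A pattern by enolate chemistry, and needs two steps after its key step where this plan needs four (ring opening, methylation, two deprotections).

**Alternative 2:** Three-component aryne coupling.
- Disconnection: the C2–O bond and the C1–carboxyl bond of ring A, both on an aryne.
- Forward key step: CsF releases the C1–C2 aryne from silyl triflate A4. The phenoxide of A5 adds at C2, the position remote from the C6 acetal oxygen, and the C1 aryl anion is trapped by CO2 to give acid A6. No ring closes.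
- For: both hindered bonds form in one operation, the inductive effect of the C6 oxygen supports the regiochemistry, and the plan is highly convergent. In convergence and atom economy of the key step it is stronger than the chosen route.
- Against: A4 is a hexasubstituted benzene with adjacent silyl and triflate groups, so the difficulty of ring A is moved, not removed. The hindered phenoxide competes with fluoride and with the carboxylate product for the aryne. The aryl anion can be protonated before carboxylation. Arynes undergo ene reactions with prenyl alkenes. Esterification, acidic acetal removal and desilylation follow.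
- Comparison: the chosen strategy needs no preformed pentasubstituted arene and its key step passes through neutral, closed-shell intermediates.

**Alternative 3:** Exchanged pyrone and alkyne partners.
- Disconnection: the C1–C6 and C4–C5 bonds of ring A.
- Forward key step: 4-aryloxypyrone A7 and prenyl siloxyalkyne A8 undergo [4+2] cycloaddition with loss of CO2 to give bis-silyl ether A9.
- For: the polarisation is equally favourable. A7 should come from a 4-hydroxy-6-methylpyrone ester by addition–elimination of the ring B phenoxide, which is easier than the pyrone of the chosen route. One fluoride treatment removes both silyl groups, so the endgame is a step shorter. On these counts it is as strong as or stronger than the chosen plan.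
- Against: the new C4–C5 bond joins the methyl-bearing pyrone carbon to a substituted alkyne carbon, a more congested closure than attack of a terminal CH. Siloxyalkynes can isomerise thermally to silylketenes by silyl shift. The skipped enyne of A8 is prone to isomerisation under the strongly basic conditions of its preparation. The aryloxy group at pyrone C4 donates more than an acyloxy group and raises the diene LUMO.
- Comparison: the chosen strategy offers an unsubstituted alkyne terminus for the hindered bond, a dienophile that cannot rearrange to a ketene, and a more electron-poor diene.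

Key step: step 10

## Route

**Step 1**
Reactants: 1 methyl acetoacetate; 2 prenyl bromide (1-bromo-3-methylbut-2-ene)
Product: 3 methyl 2-acetyl-5-methylhex-4-enoate (racemic)
Conditions: K2CO3, acetone, reflux (1 in slight excess)
Reagents that add atoms: none
Why: C-alkylation of the acetoacetate enolate by SN2 displacement at the primary allylic bromide; the excess of 1 limits dialkylation. The new stereocentre is racemic and is erased in step 2.

**Step 2**
Reactants: 3 methyl 2-acetyl-5-methylhex-4-enoate; 4 methyl 3-chloro-3-oxopropanoate
Product: 7 methyl 4-hydroxy-6-methyl-5-(3-methylbut-2-en-1-yl)-2-oxo-2H-pyran-3-carboxylate, via sodium enolate 5 (not isolated), via enol malonate 6 (not isolated)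
Conditions: NaH, THF, 0 °C; 4, −78 → 0 °C; then KOC(CH3)3, −20 → 0 °C; cold aq. HCl
Reagents that add atoms: none
Why: The chelated sodium Z-enolate of an α-substituted β-keto ester is acylated on oxygen by the acid chloride, placing the malonyl ester cis to CO2CH3. The doubly activated malonyl CH2 is then deprotonated and closes the six-membered ring by Dieckmann (Lacey-type) acylation of the neighbouring methyl ester, the closure by which O-malonyl salicylates and N-malonyl β-enamino esters give 3-alkoxycarbonyl-4-hydroxycoumarins and -pyridones. Formation of the strongly acidic pyronolate makes it irreversible, and the acidic product can be separated from neutral by-products by bicarbonate extraction.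

**Step 3**
Reactants: 7 methyl 4-hydroxy-6-methyl-5-(3-methylbut-2-en-1-yl)-2-oxo-2H-pyran-3-carboxylate
Product: 8 methyl 4-acetoxy-6-methyl-5-(3-methylbut-2-en-1-yl)-2-oxo-2H-pyran-3-carboxylate
Conditions: Ac2O, Et3N, DMAP (cat.), CH2Cl2, 0 °C; non-aqueous work-up, used promptly
Reagents that add atoms: acetic anhydride, CC(=O)OC(C)=O
Why: DMAP-catalysed O-acylation of the acidic C4 enol; C3 and C5 are both substituted, so C-acylation and acyl migration cannot compete. The acetate removes the acidic proton and keeps the pyrone electron-poor.

**Step 4**
Reactants: 9 2,4-dimethoxybenzaldehyde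
Product: 11 2,4-dimethoxyphenol, via aryl formate 10 (not isolated)
Conditions: mCPBA, CH2Cl2, 0 °C → rt; aq. NaHCO3 wash; then K2CO3 (cat.), MeOH, rt
Reagents that add atoms: 3-chloroperbenzoic acid, OOC(=O)c1cccc(Cl)c1
Why: Baeyer–Villiger (Dakin-type) oxidation: the electron-rich 2,4-dimethoxyphenyl group migrates in preference to hydride, and the aryl formate is cleaved by methanolysis.

**Step 5**
Reactants: 11 2,4-dimethoxyphenol
Product: 12 2-hydroxy-3,5-dimethoxybenzaldehyde
Conditions: MgCl2, Et3N, (CH2O)n, MeCN, reflux
Reagents that add atoms: paraformaldehyde (as formaldehyde), C=O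
Why: Magnesium-mediated ortho-formylation (Casnati–Skattebøl): the magnesium phenoxide delivers formaldehyde through a six-membered chelate to the only free ortho position, and the resulting benzylic alkoxide is oxidised by hydride transfer to a second formaldehyde.

**Step 6**
Reactants: 12 2-hydroxy-3,5-dimethoxybenzaldehyde; 13 trichloroethylene
Product: 15 2-{[(E)-1,2-dichloroethenyl]oxy}-3,5-dimethoxybenzaldehyde, via dichloroacetylene 14 (not isolated)
Conditions: K2CO3, DMF, 70 °C
Reagents that add atoms: none
Why: Base-induced dehydrochlorination of 13 gives dichloroacetylene, to which the phenoxide adds in anti fashion (vinylic substitution by elimination–addition) to give the E-dichlorovinyl ether. The C–O bond forms at a linear sp carbon, so the two ortho substituents of ring B count for little.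

**Step 7**
Reactants: 15 2-{[(E)-1,2-dichloroethenyl]oxy}-3,5-dimethoxybenzaldehyde
Product: 16 (2-{[(E)-1,2-dichloroethenyl]oxy}-3,5-dimethoxyphenyl)methanol
Conditions: NaBH4, MeOH, 0 °C
Reagents that add atoms: none
Why: Chemoselective hydride reduction of the aldehyde; the dichlorovinyl ether is inert to NaBH4.

**Step 8**
Reactants: 16 (2-{[(E)-1,2-dichloroethenyl]oxy}-3,5-dimethoxyphenyl)methanol
Product: 17 tert-butyl[(2-{[(E)-1,2-dichloroethenyl]oxy}-3,5-dimethoxyphenyl)methoxy]dimethylsilane
Conditions: TBSCl, imidazole, DMF, rt
Reagents that add atoms: tert-butyldimethylsilyl chloride, CC(C)(C)[Si](C)(C)Cl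
Why: Standard silylation of a primary benzylic alcohol. The silyl ether prevents addition of the hydroxyl group to the ynol ether and tolerates the organolithium base, heat and carbonate in methanol.

**Step 9**
Reactants: 17 tert-butyl[(2-{[(E)-1,2-dichloroethenyl]oxy}-3,5-dimethoxyphenyl)methoxy]dimethylsilane
Product: 20 tert-butyl{[2-(ethynyloxy)-3,5-dimethoxyphenyl]methoxy}dimethylsilane, via chloroalkynyl ether 18 (not isolated), via lithium acetylide 19 (not isolated)
Conditions: n-C4H9Li (2.3 equiv), THF, −78 → −40 °C; then MeOH, −78 °C; base-washed glassware, kept cold in solution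
Reagents that add atoms: none
Why: Deprotonation of the vinyl C–H and β-elimination of chloride give the chloroalkynyl ether, chlorine–lithium exchange gives the acetylide, and a proton source at low temperature gives the terminal ynol ether. This is the standard dichlorovinyl ether route to alkynyl ethers.

**Step 10**
Reactants: 8 methyl 4-acetoxy-6-methyl-5-(3-methylbut-2-en-1-yl)-2-oxo-2H-pyran-3-carboxylate; 20 tert-butyl{[2-(ethynyloxy)-3,5-dimethoxyphenyl]methoxy}dimethylsilane
Product: 22 methyl 2-acetoxy-6-(2-{[(tert-butyldimethylsilyl)oxy]methyl}-4,6-dimethoxyphenoxy)-4-methyl-3-(3-methylbut-2-en-1-yl)benzoate, via bridged lactone 21 (not isolated)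
Conditions: PhMe, 105 °C, sealed tube, Ar; 20 (1.5 equiv) added in portions
Reagents that add atoms: none
Why: Inverse-electron-demand Diels–Alder reaction followed by decarboxylative retro-Diels–Alder: the HOMO of ynol ether 20, largest on the terminal CH, meets the LUMO of pyrone 8, which is lowered by the C3 ester and the lactone carbonyl and only slightly raised by the acyloxy group. Bonding is asynchronous: the terminal CH bonds first to pyrone C6, the δ-carbon of the doubly activated dienyl system, while charge builds on the aryloxy carbon (oxocarbenium-like) and on C3 (malonate-like), which then join. This gives bridged lactone 21, whose two bridgehead centres are transient; cycloreversion expels CO2 and leaves the benzene ring. Ring A thus closes by an intermolecular [4+2] annulation that forms C1–C2 and C3–C4, and no stereocentre remains. The closest known reaction type is the cycloaddition of 3-methoxycarbonyl-2-pyrones with ketene acetals, ynamines and alkynyl ethers, which gives 2-alkoxy- or 2-aminobenzoates with the same orientation. The selectivity required is regiochemical (aryloxy carbon next to the ester) and the matched polarisation of both partners secures it; the prenyl alkene is neither electron-rich nor strained enough to compete. The acetate prevents the C4 oxygen from protonating the ynol ether and emerges as the ring A C6 ester.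

**Step 11**
Reactants: 22 methyl 2-acetoxy-6-(2-{[(tert-butyldimethylsilyl)oxy]methyl}-4,6-dimethoxyphenoxy)-4-methyl-3-(3-methylbut-2-en-1-yl)benzoate
Product: 23 methyl 6-(2-{[(tert-butyldimethylsilyl)oxy]methyl}-4,6-dimethoxyphenoxy)-2-hydroxy-4-methyl-3-(3-methylbut-2-en-1-yl)benzoate
Conditions: K2CO3, MeOH, 0 °C → rt
Reagents that add atoms: none
Why: Base-mediated methanolysis (transesterification) of an aryl acetate whose leaving group is a salicylate-type phenoxide. With methanol as solvent the methyl ester can only exchange with itself, and the alkyl silyl ether is stable to carbonate.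

**Step 12**
Reactants: 23 methyl 6-(2-{[(tert-butyldimethylsilyl)oxy]methyl}-4,6-dimethoxyphenoxy)-2-hydroxy-4-methyl-3-(3-methylbut-2-en-1-yl)benzoate
Product: 24 methyl 2-hydroxy-6-[2-(hydroxymethyl)-4,6-dimethoxyphenoxy]-4-methyl-3-(3-methylbut-2-en-1-yl)benzoate (CNP0583011.0)
Conditions: Bu4NF, AcOH, THF, 0 °C → rt
Reagents that add atoms: none
Why: Fluoride-induced cleavage of the silyl ether, driven by Si–F bond formation. Buffering with acetic acid keeps the medium near neutral, so neither lactonisation onto the ester nor cyclisation of the prenyl phenol should occur.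

## Compound list

1 | methyl acetoacetate | COC(=O)CC(C)=O | starting material
2 | prenyl bromide (1-bromo-3-methylbut-2-ene) | CC(C)=CCBr | starting material
3 | methyl 2-acetyl-5-methylhex-4-enoate (racemic) | COC(=O)C(CC=C(C)C)C(C)=O | intermediate
4 | methyl 3-chloro-3-oxopropanoate | COC(=O)CC(Cl)=O | starting material
5 | sodium (Z)-enolate of 3, sodium (Z)-4-methoxy-3-(3-methylbut-2-en-1-yl)-4-oxobut-2-en-2-olate | COC(=O)/C(CC=C(C)C)=C(/C)[O-].[Na+] | intermediate (not isolated)
6 | methyl (Z)-3-[(3-methoxy-3-oxopropanoyl)oxy]-2-(3-methylbut-2-en-1-yl)but-2-enoate | COC(=O)CC(=O)O/C(C)=C(/CC=C(C)C)C(=O)OC | intermediate (not isolated)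
7 | methyl 4-hydroxy-6-methyl-5-(3-methylbut-2-en-1-yl)-2-oxo-2H-pyran-3-carboxylate | COC(=O)C1=C(O)C(CC=C(C)C)=C(C)OC1=O | intermediate
8 | methyl 4-acetoxy-6-methyl-5-(3-methylbut-2-en-1-yl)-2-oxo-2H-pyran-3-carboxylate | COC(=O)C1=C(OC(C)=O)C(CC=C(C)C)=C(C)OC1=O | intermediate
9 | 2,4-dimethoxybenzaldehyde | COc1ccc(C=O)c(OC)c1 | starting material
10 | 2,4-dimethoxyphenyl formate | COc1ccc(OC=O)c(OC)c1 | intermediate (not isolated)
11 | 2,4-dimethoxyphenol | COc1ccc(O)c(OC)c1 | intermediate
12 | 2-hydroxy-3,5-dimethoxybenzaldehyde | COc1cc(OC)c(O)c(C=O)c1 | intermediate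
13 | trichloroethylene | ClC=C(Cl)Cl | starting material
14 | dichloroacetylene | ClC#CCl | intermediate (not isolated)
15 | 2-{[(E)-1,2-dichloroethenyl]oxy}-3,5-dimethoxybenzaldehyde | COc1cc(OC)c(O/C(Cl)=C\Cl)c(C=O)c1 | intermediate
16 | (2-{[(E)-1,2-dichloroethenyl]oxy}-3,5-dimethoxyphenyl)methanol | COc1cc(OC)c(O/C(Cl)=C\Cl)c(CO)c1 | intermediate
17 | tert-butyl[(2-{[(E)-1,2-dichloroethenyl]oxy}-3,5-dimethoxyphenyl)methoxy]dimethylsilane | COc1cc(OC)c(O/C(Cl)=C\Cl)c(CO[Si](C)(C)C(C)(C)C)c1 | intermediate
18 | tert-butyl({2-[(chloroethynyl)oxy]-3,5-dimethoxyphenyl}methoxy)dimethylsilane | COc1cc(OC)c(OC#CCl)c(CO[Si](C)(C)C(C)(C)C)c1 | intermediate (not isolated)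
19 | lithium 2-(2-{[(tert-butyldimethylsilyl)oxy]methyl}-4,6-dimethoxyphenoxy)ethynide | [Li]C#COc1c(CO[Si](C)(C)C(C)(C)C)cc(OC)cc1OC | intermediate (not isolated)
20 | tert-butyl{[2-(ethynyloxy)-3,5-dimethoxyphenyl]methoxy}dimethylsilane | C#COc1c(CO[Si](C)(C)C(C)(C)C)cc(OC)cc1OC | intermediate
21 | methyl 8-acetoxy-5-(2-{[(tert-butyldimethylsilyl)oxy]methyl}-4,6-dimethoxyphenoxy)-1-methyl-7-(3-methylbut-2-en-1-yl)-3-oxo-2-oxabicyclo[2.2.2]octa-5,7-diene-4-carboxylate (racemic; the two bridgeheads are fixed relative to each other by the bicycle) | COC(=O)C12C(=O)OC(C)(C(CC=C(C)C)=C1OC(C)=O)C=C2Oc3c(CO[Si](C)(C)C(C)(C)C)cc(OC)cc3OC | intermediate (not isolated)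
22 | methyl 2-acetoxy-6-(2-{[(tert-butyldimethylsilyl)oxy]methyl}-4,6-dimethoxyphenoxy)-4-methyl-3-(3-methylbut-2-en-1-yl)benzoate | COC(=O)c1c(Oc2c(CO[Si](C)(C)C(C)(C)C)cc(OC)cc2OC)cc(C)c(CC=C(C)C)c1OC(C)=O | intermediate
23 | methyl 6-(2-{[(tert-butyldimethylsilyl)oxy]methyl}-4,6-dimethoxyphenoxy)-2-hydroxy-4-methyl-3-(3-methylbut-2-en-1-yl)benzoate | COC(=O)c1c(Oc2c(CO[Si](C)(C)C(C)(C)C)cc(OC)cc2OC)cc(C)c(CC=C(C)C)c1O | intermediate
24 | methyl 2-hydroxy-6-[2-(hydroxymethyl)-4,6-dimethoxyphenoxy]-4-methyl-3-(3-methylbut-2-en-1-yl)benzoate (CNP0583011.0) | COC(=O)c1c(Oc2c(CO)cc(OC)cc2OC)cc(C)c(CC=C(C)C)c1O | target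

## Step count and least certain steps

Total: 12 steps. Longest linear sequence: 9 steps (steps 4 to 12, from 9). The pyrone arm (steps 1 to 3) joins at step 10.

**Step 10 (key step).** The cycloaddition is slowed by the methyl group on pyrone C6 and by the donor substituents, and it needs heat. The terminal ynol ether may be lost by thermal oligomerisation or adventitious hydration before it reacts. The ynol ether may also attack the acetyl carbonyl or pyrone C4 (acyl transfer or addition–elimination) instead of C6.

The fallback gives up the ynol ether and forms the aryl–oxygen bond by a copper-mediated coupling. It sets out from 8 and comes back to the route at 24.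
- Pyrone 8 is heated in toluene with 1,1-bis(trimethylsilyloxy)ethene, a more nucleophilic ketene acetal of the same polarity. After loss of the lactone bridge and of trimethylsilanol, aqueous work-up should give methyl 2-acetoxy-6-hydroxy-4-methyl-3-(3-methylbut-2-en-1-yl)benzoate F1.
- F1 is coupled with 2-bromo-3,5-dimethoxybenzaldehyde (CuI, N,N-dimethylglycine, Cs2CO3, dioxane, 90 °C; Ullmann-type ether synthesis assisted by the ortho formyl group) to give methyl 2-acetoxy-6-(2-formyl-4,6-dimethoxyphenoxy)-4-methyl-3-(3-methylbut-2-en-1-yl)benzoate F2. If the acetate is lost under the basic conditions, the coupling should still favour the oxygen flanked by hydrogen over the one flanked by prenyl.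
- NaBH4 in methanol reduces the aldehyde to methyl 2-acetoxy-6-[2-(hydroxymethyl)-4,6-dimethoxyphenoxy]-4-methyl-3-(3-methylbut-2-en-1-yl)benzoate F3, and K2CO3 in the same methanol removes the acetate to give 24.

**Step 2.** Acylation of enolate 5 may occur on carbon, or give the E enol ester, which cannot cyclise. The malonyl anion of 6 may fragment by E1cB loss of the β-keto ester enolate before the Dieckmann closure. Alkoxide may open the pyrone once it has formed.

The fallback builds the same pyrone from the ketone side. It sets out from 3 and comes back at 7.
- Saponification and decarboxylation of 3 (aq. NaOH, then gentle acidification and warming) give 6-methylhept-5-en-2-one F4.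
- Thermodynamic silylation (Me3SiCl, NaI, Et3N, MeCN) gives, as the major regioisomer to be purified by distillation, (Z)-trimethyl[(6-methylhepta-2,5-dien-2-yl)oxy]silane F5.
- F5 is heated with trimethyl methanetricarboxylate (diphenyl ether, 150–180 °C). C-acylation at the prenyl-bearing carbon by the ketene formed from the triester, then lactonisation with loss of methoxytrimethylsilane, should give 7.

**Step 9.** The excess organolithium may metalate ring B between the two methoxy groups or at the benzylic position. The chlorine–lithium exchange may be incomplete. The terminal ynol ether may oligomerise on concentration or storage.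

The fallback isolates a capped form of the alkyne instead of the terminal ynol ether. It sets out from 17 and comes back at 20.
- After the same treatment with n-C4H9Li, acetylide 19 is quenched with Me3SiCl instead of methanol, giving tert-butyl{[3,5-dimethoxy-2-{[2-(trimethylsilyl)ethynyl]oxy}phenyl]methoxy}dimethylsilane F6, which can be purified and stored.
- Bu4NF (1 equiv, THF, −78 °C) cleaves the alkynyl C–Si bond selectively immediately before step 10 and releases 20.

**Step 6.** The phenoxide of 12 is hindered and deactivated by the ortho formyl group (conjugation and hydrogen bonding), so vinylation may be slow. The aldehyde may suffer base-induced side reactions in hot DMF.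

The fallback changes the order of events so that no aldehyde is present. It sets out from 12 and comes back at 17.
- NaBH4 (MeOH, 0 °C) gives 2-(hydroxymethyl)-4,6-dimethoxyphenol F7.
- TBSCl and imidazole (1 equiv, CH2Cl2, 0 °C) silylate the primary alcohol in preference to the hindered, hydrogen-bonded phenol to give 2-{[(tert-butyldimethylsilyl)oxy]methyl}-4,6-dimethoxyphenol F8.
- F8 is vinylated with 13 (K2CO3, DMF, 70 °C) to give 17 directly; steps 7 and 8 fall away.

## Further compounds

F1 | step 10 | methyl 2-acetoxy-6-hydroxy-4-methyl-3-(3-methylbut-2-en-1-yl)benzoate | COC(=O)c1c(O)cc(C)c(CC=C(C)C)c1OC(C)=O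
F2 | step 10 | methyl 2-acetoxy-6-(2-formyl-4,6-dimethoxyphenoxy)-4-methyl-3-(3-methylbut-2-en-1-yl)benzoate | COC(=O)c1c(Oc2c(C=O)cc(OC)cc2OC)cc(C)c(CC=C(C)C)c1OC(C)=O
F3 | step 10 | methyl 2-acetoxy-6-[2-(hydroxymethyl)-4,6-dimethoxyphenoxy]-4-methyl-3-(3-methylbut-2-en-1-yl)benzoate | COC(=O)c1c(Oc2c(CO)cc(OC)cc2OC)cc(C)c(CC=C(C)C)c1OC(C)=O
F4 | step 2 | 6-methylhept-5-en-2-one | CC(=O)CCC=C(C)C
F5 | step 2 | (Z)-trimethyl[(6-methylhepta-2,5-dien-2-yl)oxy]silane | C/C(O[Si](C)(C)C)=C/CC=C(C)C
F6 | step 9 | tert-butyl{[3,5-dimethoxy-2-{[2-(trimethylsilyl)ethynyl]oxy}phenyl]methoxy}dimethylsilane | C[Si](C)(C)C#COc1c(CO[Si](C)(C)C(C)(C)C)cc(OC)cc1OC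
F7 | step 6 | 2-(hydroxymethyl)-4,6-dimethoxyphenol | COc1cc(OC)c(O)c(CO)c1
F8 | step 6 | 2-{[(tert-butyldimethylsilyl)oxy]methyl}-4,6-dimethoxyphenol | COc1cc(OC)c(O)c(CO[Si](C)(C)C(C)(C)C)c1
A1 | alternative 1 | (2-{[(tert-butyldimethylsilyl)oxy]methyl}-4-hydroxy-6-methoxyphenyl)[6-hydroxy-2-(methoxymethoxy)-4-methyl-3-(3-methylbut-2-en-1-yl)phenyl]methanone | COCOc1c(CC=C(C)C)c(C)cc(O)c1C(=O)c1c(CO[Si](C)(C)C(C)(C)C)cc(O)cc1OC
A2 | alternative 1 | racemic 2'-{[(tert-butyldimethylsilyl)oxy]methyl}-6'-methoxy-4-(methoxymethoxy)-6-methyl-5-(3-methylbut-2-en-1-yl)-3H-spiro[benzofuran-2,1'-cyclohexa[2,5]diene]-3,4'-dione | COCOc1c(CC=C(C)C)c(C)cc2OC3(C(=O)c12)C(CO[Si](C)(C)C(C)(C)C)=CC(=O)C=C3OC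
A3 | alternative 1 | methyl 6-(2-{[(tert-butyldimethylsilyl)oxy]methyl}-4-hydroxy-6-methoxyphenoxy)-2-(methoxymethoxy)-4-methyl-3-(3-methylbut-2-en-1-yl)benzoate | COCOc1c(CC=C(C)C)c(C)cc(Oc2c(CO[Si](C)(C)C(C)(C)C)cc(O)cc2OC)c1C(=O)OC
A4 | alternative 2 | 3-(methoxymethoxy)-5-methyl-4-(3-methylbut-2-en-1-yl)-2-(trimethylsilyl)phenyl trifluoromethanesulfonate | COCOc1c(CC=C(C)C)c(C)cc(OS(=O)(=O)C(F)(F)F)c1[Si](C)(C)C
A5 | alternative 2 | 2,4-dimethoxy-6-{[(triisopropylsilyl)oxy]methyl}phenol | COc1cc(OC)c(O)c(CO[Si](C(C)C)(C(C)C)C(C)C)c1
A6 | alternative 2 | 6-(2,4-dimethoxy-6-{[(triisopropylsilyl)oxy]methyl}phenoxy)-2-(methoxymethoxy)-4-methyl-3-(3-methylbut-2-en-1-yl)benzoic acid | OC(=O)c1c(Oc2c(CO[Si](C(C)C)(C(C)C)C(C)C)cc(OC)cc2OC)cc(C)c(CC=C(C)C)c1OCOC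
A7 | alternative 3 | methyl 4-(2-{[(tert-butyldimethylsilyl)oxy]methyl}-4,6-dimethoxyphenoxy)-6-methyl-2-oxo-2H-pyran-3-carboxylate | COC(=O)C1=C(Oc2c(CO[Si](C)(C)C(C)(C)C)cc(OC)cc2OC)C=C(C)OC1=O
A8 | alternative 3 | triisopropyl[(5-methylhex-4-en-1-yn-1-yl)oxy]silane | CC(C)=CCC#CO[Si](C(C)C)(C(C)C)C(C)C
A9 | alternative 3 | methyl 6-(2-{[(tert-butyldimethylsilyl)oxy]methyl}-4,6-dimethoxyphenoxy)-4-methyl-3-(3-methylbut-2-en-1-yl)-2-[(triisopropylsilyl)oxy]benzoate | COC(=O)c1c(Oc2c(CO[Si](C)(C)C(C)(C)C)cc(OC)cc2OC)cc(C)c(CC=C(C)C)c1O[Si](C(C)C)(C(C)C)C(C)C
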